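**Retrosynthetic overview**
1. Target ⇐ hydroxyl-directed epoxidation of the C4=C5 cyclopentene and esterification at C10; the cyclopentene is carried as a cis-fused β-lactone and unmasked late by loss of CO2.
2. Seven-membered ring ⇐ intramolecular carbonyl-ene closure of C1–C10 (aldehyde onto an isobutenyl group), which sets C1 and C10; the isopropenyl group is then hydrogenated.
3. Key bond C2–C6 (ring fusion) and the five-membered ring ⇐ carbene-catalysed homoenolate [3+2] annulation of a β-alkyl enal (C5–C10 plus the later CO2 carbon) with commercial 6-methylhepta-3,5-dien-2-one (C1–C4): the enal β-carbon, made nucleophilic, attacks the enone β-carbon.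
4. Enal ⇐ (S)-2-methylepichlorohydrin as the C8 linchpin: 1,3-dithiane (masked C10 aldehyde), then vinyl Grignard, then cross-metathesis with crotonaldehyde.
5. Ring order: five-membered ring (as lactone-fused cyclopentane) → seven-membered ring → oxirane.

Locants used for all ring compounds: C1 = CH bearing isopropyl/isopropenyl; C2 and C6 = ring-fusion carbons (C2 next to C1); C3 = CH2; C4 = C–CH3; C5 = CH; C7 = CH2; C8 = C(CH3)–O; C9 = CH2; C10 = CH–O. The target is (1S,2R,4R,5S,6S,8R,10S): trans ring fusion, all ring substituents equatorial except the axial C8 hydroxyl, oxirane cis to that hydroxyl.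

Assumption 1: (S)-2-(chloromethyl)-2-methyloxirane is bought as the single enantiomer (its racemate is a bulk chemical).
Assumption 2: the sense of induction of the chiral imidazolium salt in step 4 is taken from the chalcone series; if it is the reverse, the mirror-image salt (from the other commercial aminoindanol enantiomer) is used and nothing else changes.

**Route**

Step 1
Reactants: 1 1,3-dithiane (the six-membered 1,3-dithiacyclohexane); 2 (S)-2-(chloromethyl)-2-methyloxirane
Product: 5 (S)-2-[(2-methyloxiran-2-yl)methyl]-1,3-dithiane, via 2-lithio-1,3-dithiane 3 (not isolated), via lithium chloro alkoxide 4 (not isolated)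
Conditions: n-BuLi, THF, −30 °C; then 2, −78 to 23 °C
Reagents that add atoms: none
Why: Dithiane alkylation through the epichlorohydrin relay: the formyl-anion equivalent 3 opens the oxirane of 2 at its CH2 and the chloro alkoxide 4 closes a new oxirane onto the former CH2Cl on warming; no bond to the quaternary carbon is touched, so its configuration (the future C8) is carried over.

Step 2
Reactants: 5 (S)-2-[(2-methyloxiran-2-yl)methyl]-1,3-dithiane; 6 vinylmagnesium bromide
Product: 8 triethyl{[(2R)-1-(1,3-dithian-2-yl)-2-methylpent-4-en-2-yl]oxy}silane, via bromomagnesium alkoxide 7 (not isolated)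
Conditions: CuI (10 mol %), THF, −30 to 0 °C; then TESOTf, −30 to 23 °C
Reagents that add atoms: triethylsilyl trifluoromethanesulfonate CC[Si](CC)(CC)OS(=O)(=O)C(F)(F)F
Why: Copper-catalysed SN2 opening of the 2,2-disubstituted oxirane at its CH2 by the vinyl Grignard reagent, then silylation of the tertiary magnesium alkoxide 7 in the same flask; C8 is untouched, and the oxygen must be capped because a free hydroxyl would intercept the acyl azolium in step 4.

Step 3
Reactants: 8 triethyl{[(2R)-1-(1,3-dithian-2-yl)-2-methylpent-4-en-2-yl]oxy}silane; 9 (E)-but-2-enal (crotonaldehyde)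
Product: 10 (2E,5R)-6-(1,3-dithian-2-yl)-5-methyl-5-[(triethylsilyl)oxy]hex-2-enal
Conditions: second-generation Hoveyda–Grubbs catalyst (5 mol %), 9 (5 equiv), CH2Cl2, 40 °C
Reagents that add atoms: none
Why: Olefin cross-metathesis of the terminal alkene with excess crotonaldehyde gives the E-enal under thermodynamic control; silyl ether and dithiane are spectators.

Step 4
Reactants: 10 (2E,5R)-6-(1,3-dithian-2-yl)-5-methyl-5-[(triethylsilyl)oxy]hex-2-enal; 11 (3E)-6-methylhepta-3,5-dien-2-one
Product: 12 (1R,2S,3R,5S)-2-{(2R)-3-(1,3-dithian-2-yl)-2-methyl-2-[(triethylsilyl)oxy]propyl}-5-methyl-3-(2-methylprop-1-en-1-yl)-6-oxabicyclo[3.2.0]heptan-7-one (cis-fused β-lactone; the two ring side chains trans)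
Conditions: (5aS,10bR) cis-1-amino-2-indanol-derived N-mesityl imidazolium chloride (tetracyclic indeno-oxazino-imidazolium carbene precursor, 10 mol %), DBU (10 mol %), THF, 4 Å sieves, 23 to 40 °C; 10 added slowly to 11 (2 equiv)
Reagents that add atoms: none
Why: Proposed new method: the carbene adds to the aldehyde of 10 and the resulting Breslow intermediate is a homoenolate (nucleophilic enal β-carbon, reversed polarity) that bonds C6 to the electrophilic β-carbon C2 of 11 (δ-attack is blocked by the gem-dimethyl terminus), the azolium enol then closes the five-membered ring by aldol addition to the methyl ketone and the tertiary alkoxide acylates itself to the β-lactone, which should survive because the C4–O carbon carries only alkyl groups; the closest known reaction is the carbene-catalysed [3+2] annulation of enals with chalcones and dienones, where imidazolylidenes give the 3,4-trans cyclopentane and chiral aminoindanol azolium salts set the absolute configuration, so C2 and C6 are set trans by the catalyst while C4 and C5 (assigned by analogy) are erased in step 9; new here are two aliphatic partners and an enolisable methyl ketone.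

Step 5
Reactants: 12 β-lactone dithiane
Product: 13 (3R)-3-methyl-4-[(1R,2S,3R,5S)-5-methyl-3-(2-methylprop-1-en-1-yl)-7-oxo-6-oxabicyclo[3.2.0]heptan-2-yl]-3-[(triethylsilyl)oxy]butanal
Conditions: MeI, CaCO3, MeCN/H2O (9:1), 40 °C
Reagents that add atoms: water O
Why: Alkylative thioacetal cleavage (S-methylation, hydrolysis of the sulfonium) under carbonate-buffered neutral conditions that leave the β-lactone, silyl ether and alkene alone; no stereocentre is involved.

Step 6
Reactants: 13 lactone aldehyde
Product: 14 lactone alcohol (1R,2R,4S,5R,6S,8R,10S): trans-fused hydroazulene core; 1-isopropenyl; 10-OH; 8-methyl-8-OSiEt3; cis β-lactone (O on C4 with 4-methyl; C=O on C5)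
Conditions: Me2AlCl (1.5 equiv), CH2Cl2, −78 to −30 °C; aqueous HCl work-up
Reagents that add atoms: none
Why: Lewis-acid intramolecular carbonyl-ene reaction of the citronellal-to-isopulegol kind: the aldehyde carbon bonds to the CH terminus of the isobutenyl group with hydrogen transfer from a methyl group, and the chair-like seven-membered transition state places the new isopropenyl (C1) and hydroxyl (C10) equatorial, trans to each other, with the C8 methyl equatorial; the cyclopentene, which would otherwise win by six-membered closure onto C5, is still masked as the lactone.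

Step 7
Reactants: 14 lactone alcohol; 15 4-(benzyloxy)benzoyl chloride
Product: 16 4-(benzyloxy)benzoate of 14 at O-10 (1R,2R,4S,5R,6S,8R,10S)
Conditions: Et3N, DMAP (0.2 equiv), CH2Cl2, 23 to 40 °C
Reagents that add atoms: none
Why: DMAP-catalysed acylation (acyl pyridinium) of the only free hydroxyl; C10 configuration is retained.

Step 8
Reactants: 16 benzyl-protected ester
Product: 17 lactone phenol (1S,2R,4S,5R,6S,8R,10S): 1-isopropyl; 10-O-(4-hydroxybenzoyl); 8-OSiEt3; β-lactone retained
Conditions: H2 (1 atm), Pd/C (10 wt %), EtOAc, 23 °C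
Reagents that add atoms: none
Why: Heterogeneous hydrogenation saturates the 1,1-disubstituted alkene to isopropyl (no new stereocentre) and hydrogenolyses the benzyl ether in one operation; no other alkene is present because the cyclopentene is still the lactone.

Step 9
Reactants: 17 lactone phenol
Product: 18 cyclopentene silyl ether (1S,2R,6S,8R,10S): C4=C5 alkene with 4-methyl; 10-O-(4-hydroxybenzoyl); 8-OSiEt3
Conditions: toluene, 150 °C (sealed tube)
Reagents that add atoms: none
Why: Thermal [2+2] cycloreversion of the β-lactone (stereospecific syn loss of CO2) places the double bond exactly between C4 and C5.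

Step 10
Reactants: 18 cyclopentene silyl ether
Product: 19 cyclopentene diol monoester (1S,2R,6S,8R,10S): as 18 with free 8-OH
Conditions: HF·pyridine, THF, 0 to 23 °C
Reagents that add atoms: none
Why: Fluoride cleavage of the Si–O bond of the tertiary triethylsilyl ether under buffered conditions that spare the alkene, ester and phenol.

Step 11
Reactants: 19 cyclopentene diol monoester
Product: 20 target CNP0245441.1 (1S,2R,4R,5S,6S,8R,10S)
Conditions: VO(acac)2 (5 mol %), t-BuOOH (1.5 equiv), CH2Cl2, 0 to 23 °C
Reagents that add atoms: tert-butyl hydroperoxide CC(C)(C)OO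
Why: Vanadium-catalysed hydroxyl-directed epoxidation: the axial C8 hydroxyl, bishomoallylic to C4=C5 and on the α-face, binds the vanadium peroxide and delivers oxygen to that face, setting C4 and C5 cis to the C8 hydroxyl; the same syn relationship rules out backside opening of the oxirane by that hydroxyl.

**Compound list**
1 | 1,3-dithiane | C1CSCSC1 | starting material
2 | (S)-2-(chloromethyl)-2-methyloxirane | ClC[C@@]1(C)OC1 | starting material
3 | 2-lithio-1,3-dithiane | [Li]C1SCCCS1 | intermediate
4 | lithium chloro alkoxide: lithium (2S)-1-chloro-3-(1,3-dithian-2-yl)-2-methylpropan-2-olate | ClC[C@@](C)(O[Li])CC1SCCCS1 | intermediate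
5 | (S)-2-[(2-methyloxiran-2-yl)methyl]-1,3-dithiane | C1[C@@](C)(O1)CC2SCCCS2 | intermediate
6 | vinylmagnesium bromide | C=C[Mg]Br | starting material
7 | bromomagnesium alkoxide: bromomagnesium (2R)-1-(1,3-dithian-2-yl)-2-methylpent-4-en-2-olate | C=CC[C@@](C)(O[Mg]Br)CC1SCCCS1 | intermediate
8 | triethyl{[(2R)-1-(1,3-dithian-2-yl)-2-methylpent-4-en-2-yl]oxy}silane | C=CC[C@@](C)(O[Si](CC)(CC)CC)CC1SCCCS1 | intermediate
9 | (E)-but-2-enal (crotonaldehyde) | C/C=C/C=O | starting material
10 | (2E,5R)-6-(1,3-dithian-2-yl)-5-methyl-5-[(triethylsilyl)oxy]hex-2-enal | O=C/C=C/C[C@@](C)(O[Si](CC)(CC)CC)CC1SCCCS1 | intermediate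
11 | (3E)-6-methylhepta-3,5-dien-2-one | CC(=O)/C=C/C=C(C)C | starting material
12 | (1R,2S,3R,5S)-2-{(2R)-3-(1,3-dithian-2-yl)-2-methyl-2-[(triethylsilyl)oxy]propyl}-5-methyl-3-(2-methylprop-1-en-1-yl)-6-oxabicyclo[3.2.0]heptan-7-one | CC(C)=C[C@@H]1C[C@]2(C)OC(=O)[C@@H]2[C@H]1C[C@@](C)(O[Si](CC)(CC)CC)CC3SCCCS3 | intermediate
13 | (3R)-3-methyl-4-[(1R,2S,3R,5S)-5-methyl-3-(2-methylprop-1-en-1-yl)-7-oxo-6-oxabicyclo[3.2.0]heptan-2-yl]-3-[(triethylsilyl)oxy]butanal | CC(C)=C[C@@H]1C[C@]2(C)OC(=O)[C@@H]2[C@H]1C[C@@](C)(O[Si](CC)(CC)CC)CC=O | intermediate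
14 | lactone alcohol (1R,2R,4S,5R,6S,8R,10S), 1-isopropenyl, 10-OH, 8-OSiEt3 | CC(=C)[C@H]1[C@@H]2C[C@]3(C)OC(=O)[C@@H]3[C@H]2C[C@@](C)(O[Si](CC)(CC)CC)C[C@@H]1O | intermediate
15 | 4-(benzyloxy)benzoyl chloride | O=C(Cl)c1ccc(OCc2ccccc2)cc1 | starting material
16 | 4-(benzyloxy)benzoate of 14 at O-10 | CC(=C)[C@H]1[C@@H]2C[C@]3(C)OC(=O)[C@@H]3[C@H]2C[C@@](C)(O[Si](CC)(CC)CC)C[C@@H]1OC(=O)c1ccc(OCc2ccccc2)cc1 | intermediate
17 | lactone phenol (1S,2R,4S,5R,6S,8R,10S), 1-isopropyl, 10-O-(4-hydroxybenzoyl), 8-OSiEt3 | CC(C)[C@H]1[C@@H]2C[C@]3(C)OC(=O)[C@@H]3[C@H]2C[C@@](C)(O[Si](CC)(CC)CC)C[C@@H]1OC(=O)c1ccc(O)cc1 | intermediate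
18 | cyclopentene silyl ether (1S,2R,6S,8R,10S) | CC(C)[C@H]1[C@@H]2CC(C)=C[C@H]2C[C@@](C)(O[Si](CC)(CC)CC)C[C@@H]1OC(=O)c1ccc(O)cc1 | intermediate
19 | cyclopentene diol monoester (1S,2R,6S,8R,10S) | CC(C)[C@H]1[C@@H]2CC(C)=C[C@H]2C[C@@](C)(O)C[C@@H]1OC(=O)c1ccc(O)cc1 | intermediate
20 | CNP0245441.1 (1S,2R,4R,5S,6S,8R,10S) | CC(C)[C@H]1[C@@H]2C[C@@]3(C)O[C@H]3[C@H]2C[C@@](C)(O)C[C@@H]1OC(=O)c1ccc(O)cc1 | target

**Totals**
Total step count: 11. Longest linear sequence: 11 (1 and 2 to 20); 6, 9, 11 and 15 are bought.

**Three steps most likely to fail, with fallbacks**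

Step 4 is the main risk. Neither partner is of the aryl type for which this annulation is established, the methyl ketone is enolisable, the chiral imidazolium salt must be made, and the enal can dimerise or lose its silyloxy group by γ-deprotonation. The lactone might also lose CO2 early, which would expose the cyclopentene to steps 6 and 8. The fallback sets out from 10 and 11 and comes back at 12. It gives up catalyst control for interception and separation: achiral 1,3-dimesitylimidazol-2-ylidene (imidazolium chloride, DBU) in THF/MeOH lets methanol trap the acyl azolium, giving the trans methyl hydroxy ester F1 together with its ring-inverted diastereomer F2. The two are separable by chromatography because C8 is fixed. LiOH then gives the hydroxy acid F3, and PhSO2Cl/pyridine at 0 °C closes it to 12.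

Step 6 is the second risk. A seven-membered carbonyl-ene closure is slower than the six-membered model, and Me2AlCl may ionise the tertiary lactone C–O bond or give a chloro alcohol. The fallback sets out from 13 and comes back at 14, replacing the cationic closure by a reductive organochromium one. PhSeCl (10 mol %) with N-chlorosuccinimide converts the isobutenyl group into the transposed allylic chloride F4 (C1H(Cl)–C(CH3)=CH2; C1 epimers are of no consequence). CrCl2 (divalent chromium) in THF at high dilution then forms the allylchromium, which adds through its γ-carbon C1 to the aldehyde in a Nozaki–Hiyama cyclisation, again giving the trans hydroxyl/isopropenyl pair of 14.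

Step 11 is the third risk. The intrinsic bias of the cyclopentene probably favours the face anti to C7, so the outcome depends on the C8 hydroxyl reaching the alkene; the free phenol may also bind vanadium. The fallback sets out from 18 and comes back at 20, building the oxirane by anti addition and displacement instead of direct oxygen transfer. With the α-face shielded by the axial C8 silyl ether, NBS in THF/H2O at 0 °C forms the bromonium ion on the β-face (the trisubstituted alkene reacts far faster than the ester-deactivated phenol ring) and water opens it at tertiary C4 from the α-face, giving the bromohydrin F5. K2CO3 in MeOH closes the α-oxirane to the epoxy silyl ether F6, and TBAF in THF gives 20.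

**Further compounds**
F1 | step 4 | methyl hydroxy ester with the ring configuration of 12: methyl 2-hydroxy-2-methyl-4-(2-methylprop-1-en-1-yl)-5-{(2R)-3-(1,3-dithian-2-yl)-2-methyl-2-[(triethylsilyl)oxy]propyl}cyclopentane-1-carboxylate | CC(C)=C[C@@H]1C[C@](C)(O)[C@H](C(=O)OC)[C@H]1C[C@@](C)(O[Si](CC)(CC)CC)CC2SCCCS2
F2 | step 4 | diastereomer of F1 with all four ring centres inverted | CC(C)=C[C@H]1C[C@@](C)(O)[C@@H](C(=O)OC)[C@@H]1C[C@@](C)(O[Si](CC)(CC)CC)CC2SCCCS2
F3 | step 4 | hydroxy acid from F1 | CC(C)=C[C@@H]1C[C@](C)(O)[C@H](C(=O)O)[C@H]1C[C@@](C)(O[Si](CC)(CC)CC)CC2SCCCS2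
F4 | step 6 | allylic chloride of 13 (1-chloro-2-methylprop-2-en-1-yl group on the lactone ring) | CC(=C)C(Cl)[C@@H]1C[C@]2(C)OC(=O)[C@@H]2[C@H]1C[C@@](C)(O[Si](CC)(CC)CC)CC=O
F5 | step 11 | bromohydrin of 18 (4-OH on the α-face, 5-Br on the β-face) | CC(C)[C@H]1[C@@H]2C[C@@](C)(O)[C@H](Br)[C@H]2C[C@@](C)(O[Si](CC)(CC)CC)C[C@@H]1OC(=O)c1ccc(O)cc1
F6 | step 11 | 8-O-triethylsilyl ether of 20 | CC(C)[C@H]1[C@@H]2C[C@@]3(C)O[C@H]3[C@H]2C[C@@](C)(O[Si](CC)(CC)CC)C[C@@H]1OC(=O)c1ccc(O)cc1
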